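**Plan**

1. Locants: C1 lactone C=O, C2 its CH2, C3 the CH–O–O ring-fusion carbon, C4 the C(CH3)–O ring-fusion carbon, C5 ring CH2, C6 the C(CH3)–O–O carbon, C7–C16 the side chain. Retrosynthetic cuts in order: C10=C11 (Julia–Kocienski), C6–C7 (substitution at a C6 peroxyketal), C1–C2 together with C3–O (one cascade), C2=C3 (HWE), C5–isopropenyl (epoxide opening).
2. Enabling feature: in the lactone-fused 1,2-dioxane, the peroxide-bearing C3 is β and C2 is α to the lactone carbonyl C1, and the lactone oxygen sits on the adjacent quaternary C4. A C6 hydroperoxide can therefore add to a C2=C3 acceptor, and the C2 carbanion so formed can close the γ-lactone on a carbonate carried by the C4 oxygen.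
3. Helpers: a 2-(trimethylsilyl)ethyl carbonate on O–C4 (tether that delivers C1), a 2-(trimethylsilyl)ethyl ester on C2 (activating group, removed by fluoride then decarboxylation), a methoxy peroxyketal at C6 (from ozonolysis, ionised later).
4. Forward order: acyclic C4 carbinol, enoate carbonate, hydroperoxy ketal, then the 1,2-dioxane ring and the γ-lactone ring in one flask, then the C7–C10 stub at C6, then the full side chain by olefination.
5. Stereochemistry: C4 from (R)-2-methylglycidol; C3 from C4 through the cis-fusion requirement of the cascade; C6 from axial attack on the bicyclic peroxycarbenium ion anti to the C4 methyl; E alkenes from HWE, s-trans dienol ether geometry, cross-metathesis and Julia–Kocienski.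

Key step: step 7

Remark: (R)-2-methylglycidol is taken as commercially available; the peroxyketal carbon C6 of 10–14 forms as both epimers and is carried as such, because step 10 ionises it.

**Step 1**
Reactants: 1 (R)-2-methylglycidol; 2 isopropenylmagnesium bromide
Product: 3 (S)-2,4-dimethylpent-4-ene-1,2-diol
Conditions: 2 (2.5 equiv), CuBr·SMe2 (10 mol %), THF, −30 → 0 °C
Reagents that add atoms: none
Why: Copper-catalysed Grignard opening of the 2,2-disubstituted epoxide at its unhindered CH2 terminus (SN2) breaks no bond to the carbinol stereocentre, so the future C4 comes unchanged from 1 (the descriptor changes only through CIP priorities).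

**Step 2**
Reactants: 3 (S)-2,4-dimethylpent-4-ene-1,2-diol
Product: 4 (S)-2-hydroxy-2,4-dimethylpent-4-enal
Conditions: IBX (1.5 equiv), EtOAc, 75 °C; filter, use crude
Reagents that add atoms: none
Why: 2-Iodoxybenzoic acid should oxidise the primary alcohol of the 1,2-diol to the aldehyde without glycol cleavage, and the tertiary hydroxyl cannot be oxidised.

**Step 3**
Reactants: 5 diethylphosphonoacetic acid; 6 2-(trimethylsilyl)ethanol
Product: 7 2-(trimethylsilyl)ethyl 2-(diethoxyphosphoryl)acetate
Conditions: DCC, DMAP (cat.), CH2Cl2, 0 °C → rt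
Reagents that add atoms: none
Why: Steglich esterification of the acid with an unhindered primary alcohol.

**Step 4**
Reactants: 4 (S)-2-hydroxy-2,4-dimethylpent-4-enal; 7 2-(trimethylsilyl)ethyl 2-(diethoxyphosphoryl)acetate
Product: 8 2-(trimethylsilyl)ethyl (2E,4S)-4-hydroxy-4,6-dimethylhepta-2,6-dienoate
Conditions: LiCl, DBU, MeCN, 0 °C → rt
Reagents that add atoms: none
Why: Horner–Wadsworth–Emmons olefination under LiCl/amine conditions is mild enough for a free α-hydroxy aldehyde and should give the E enoate from the α-branched aldehyde.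

**Step 5**
Reactants: 8 2-(trimethylsilyl)ethyl (2E,4S)-4-hydroxy-4,6-dimethylhepta-2,6-dienoate
Product: 9 2-(trimethylsilyl)ethyl (2E,4S)-4,6-dimethyl-4-({[2-(trimethylsilyl)ethoxy]carbonyl}oxy)hepta-2,6-dienoate
Conditions: LiN(SiMe3)2, THF, −78 °C; 4-nitrophenyl 2-(trimethylsilyl)ethyl carbonate, −78 → 0 °C; aq NH4Cl
Reagents that add atoms: 4-nitrophenyl 2-(trimethylsilyl)ethyl carbonate, C[Si](C)(C)CCOC(=O)Oc1ccc(cc1)[N+](=O)[O-]
Why: Alkoxycarbonyl transfer from the activated aryl carbonate to the lithium alkoxide of the hindered tertiary alcohol installs the C1 tether, with the same alkoxy group as the ester so that later alkoxide exchange is degenerate.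

**Step 6**
Reactants: 9 2-(trimethylsilyl)ethyl (2E,4S)-4,6-dimethyl-4-({[2-(trimethylsilyl)ethoxy]carbonyl}oxy)hepta-2,6-dienoate
Product: 10 2-(trimethylsilyl)ethyl (2E,4S)-6-hydroperoxy-6-methoxy-4-methyl-4-({[2-(trimethylsilyl)ethoxy]carbonyl}oxy)hept-2-enoate
Conditions: O3 (1 equiv, Sudan Red 7B end point), CH2Cl2/MeOH, NaHCO3, −78 °C; N2 purge, concentrate cold
Reagents that add atoms: ozone, [O-][O+]=O; methanol, CO
Why: Ozonolysis in methanol should cleave only the electron-rich 1,1-disubstituted alkene (the enoate is far less reactive), and solvent capture of the more substituted carbonyl oxide gives the tertiary α-methoxy hydroperoxide as both C6 epimers.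

**Step 7**
Reactants: 10 2-(trimethylsilyl)ethyl (2E,4S)-6-hydroperoxy-6-methoxy-4-methyl-4-({[2-(trimethylsilyl)ethoxy]carbonyl}oxy)hept-2-enoate
Product: 12 2-(trimethylsilyl)ethyl (4aS,7aS)-3-methoxy-3,4a-dimethyl-6-oxohexahydro-3H-furo[3,2-c][1,2]dioxine-7-carboxylate, via oxa-Michael adduct 11 (not isolated)
Conditions: KOtBu (1.1 equiv), THF, −40 → 0 °C; AcOH quench
Reagents that add atoms: none
Why: Proposed new method: the potassium hydroperoxide adds 6-exo-trig to C3 of the enoate (oxa-Michael; closest known type is the base-mediated cyclisation of hydroperoxy ketals onto enoates to 1,2-dioxanes), and the ester enolate generated at C2 attacks the carbonate carbonyl on the C4 oxygen 5-exo-trig (intramolecular Claisen acylation, as in Michael–Dieckmann annulations), expelling 2-(trimethylsilyl)ethoxide and forming the C1–C2 bond. The 1,2-dioxane ring closes by C–O bond formation (6-exo-trig) and the γ-lactone ring by C–C bond formation (5-exo-trig at the carbonate carbonyl). C3 is controlled by C4: the Michael step is reversible and only the adduct whose C2 arm is cis to the C4 carbonate oxygen can reach the carbonate, so the cis-fused 3S isomer is drained, while C2 is a transient enolisable centre that is erased in step 8. The step needs C-acylation by the C2 enolate in preference to attack of peroxide anion or alkoxide on the carbonate or ester; this is secured by the five-membered transition state open only to C2, by the matched alkoxy groups, and by final deprotonation of the 1,3-dicarbonyl product, which consumes the liberated alkoxide and pulls the equilibria forward.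

**Step 8**
Reactants: 12 2-(trimethylsilyl)ethyl (4aS,7aS)-3-methoxy-3,4a-dimethyl-6-oxohexahydro-3H-furo[3,2-c][1,2]dioxine-7-carboxylate
Product: 14 (4aS,7aS)-3-methoxy-3,4a-dimethyltetrahydro-3H-furo[3,2-c][1,2]dioxin-6(4H)-one, via carboxylic acid 13 (not isolated)
Conditions: Bu4NF, AcOH, THF, 0 °C → rt; then toluene, 90 °C
Reagents that add atoms: none
Why: Buffered fluoride should cleave the 2-(trimethylsilyl)ethyl ester by β-elimination, and the resulting β-carbonyl acid should lose CO2 through the cyclic six-membered transition state on gentle heating, removing the C2 activating group.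

**Step 9**
Reactants: 15 3-methylbut-2-enal
Product: 16 (E)-trimethyl[(3-methylbuta-1,3-dien-1-yl)oxy]silane
Conditions: Me3SiCl, Et3N, ZnCl2 (cat.), Et2O, reflux
Reagents that add atoms: chlorotrimethylsilane, C[Si](C)(C)Cl
Why: Soft enolisation of the enal removes a γ-proton and silylates on oxygen to give the 1-siloxy diene.

**Step 10**
Reactants: 14 (4aS,7aS)-3-methoxy-3,4a-dimethyltetrahydro-3H-furo[3,2-c][1,2]dioxin-6(4H)-one; 16 (E)-trimethyl[(3-methylbuta-1,3-dien-1-yl)oxy]silane
Product: 17 (2E)-4-[(3R,4aS,7aS)-3,4a-dimethyl-6-oxohexahydro-3H-furo[3,2-c][1,2]dioxin-3-yl]-3-methylbut-2-enal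
Conditions: 16 (2 equiv), Me3SiOTf (20 mol %), CH2Cl2, −78 °C; Et3N quench
Reagents that add atoms: none
Why: Me3SiOTf should ionise both peroxyketal epimers to one peroxycarbenium ion, which is captured at the γ-terminus of the s-trans dienol ether (vinylogous Mukaiyama-type substitution of a peroxyketal, giving the E enal) by axial attack on the half-chair from the face of the C4 lactone oxygen, since the other face would place the nucleophile 1,3-diaxial to the C4 methyl, so the C6 methyl ends cis to the C4 methyl.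

**Step 11**
Reactants: 18 hex-5-en-1-ol; 19 styrene
Product: 20 (E)-6-phenylhex-5-en-1-ol
Conditions: 19 (3 equiv), second-generation Grubbs catalyst (2 mol %), CH2Cl2, 40 °C
Reagents that add atoms: none
Why: Olefin cross-metathesis of a terminal alkene with styrene should give the E styrenyl alkene under thermodynamic control.

**Step 12**
Reactants: 20 (E)-6-phenylhex-5-en-1-ol; 21 1-phenyl-1H-tetrazole-5-thiol
Product: 22 (E)-1-phenyl-5-[(6-phenylhex-5-en-1-yl)sulfanyl]-1H-tetrazole
Conditions: PPh3, DIAD, THF, 0 °C → rt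
Reagents that add atoms: none
Why: Mitsunobu thioetherification of the primary alcohol with the acidic tetrazole thiol.

**Step 13**
Reactants: 22 (E)-1-phenyl-5-[(6-phenylhex-5-en-1-yl)sulfanyl]-1H-tetrazole
Product: 23 (E)-1-phenyl-5-[(6-phenylhex-5-en-1-yl)sulfonyl]-1H-tetrazole
Conditions: (NH4)6Mo7O24·4H2O (10 mol %), 30% aq H2O2, EtOH, 0 °C → rt
Reagents that add atoms: hydrogen peroxide, OO
Why: Molybdate-catalysed peroxide oxidation should take the sulfide to the sulfone without epoxidising the styrene.

**Step 14**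
Reactants: 17 (2E)-4-[(3R,4aS,7aS)-3,4a-dimethyl-6-oxohexahydro-3H-furo[3,2-c][1,2]dioxin-3-yl]-3-methylbut-2-enal; 23 (E)-1-phenyl-5-[(6-phenylhex-5-en-1-yl)sulfonyl]-1H-tetrazole
Product: 24 plakortolide H
Conditions: 23 (1.3 equiv), KN(SiMe3)2, DME, −60 °C; then 17, −60 °C → rt; aq NH4Cl
Reagents that add atoms: none
Why: Julia–Kocienski olefination of the enal with the metalated phenyltetrazolyl sulfone (addition, Smiles rearrangement, loss of SO2 and tetrazololate) should give the E C10=C11 bond at low temperature without disturbing the β-peroxy lactone or the existing E alkenes.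

**Compound list**

1 | (R)-2-methylglycidol, (R)-(2-methyloxiran-2-yl)methanol | C[C@@]1(CO)CO1 | starting material
2 | isopropenylmagnesium bromide | CC(=C)[Mg]Br | starting material
3 | (S)-2,4-dimethylpent-4-ene-1,2-diol | C=C(C)C[C@](CO)(C)O | intermediate
4 | (S)-2-hydroxy-2,4-dimethylpent-4-enal | C=C(C)C[C@](C=O)(C)O | intermediate
5 | diethylphosphonoacetic acid | CCOP(=O)(CC(=O)O)OCC | starting material
6 | 2-(trimethylsilyl)ethanol | C[Si](C)(C)CCO | starting material
7 | 2-(trimethylsilyl)ethyl 2-(diethoxyphosphoryl)acetate | CCOP(=O)(CC(=O)OCC[Si](C)(C)C)OCC | intermediate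
8 | 2-(trimethylsilyl)ethyl (2E,4S)-4-hydroxy-4,6-dimethylhepta-2,6-dienoate | C=C(C)C[C@](/C=C/C(=O)OCC[Si](C)(C)C)(C)O | intermediate
9 | 2-(trimethylsilyl)ethyl (2E,4S)-4,6-dimethyl-4-({[2-(trimethylsilyl)ethoxy]carbonyl}oxy)hepta-2,6-dienoate | C=C(C)C[C@](/C=C/C(=O)OCC[Si](C)(C)C)(C)OC(=O)OCC[Si](C)(C)C | intermediate
10 | 2-(trimethylsilyl)ethyl (2E,4S)-6-hydroperoxy-6-methoxy-4-methyl-4-({[2-(trimethylsilyl)ethoxy]carbonyl}oxy)hept-2-enoate (both C6 epimers) | COC(C)(OO)C[C@](/C=C/C(=O)OCC[Si](C)(C)C)(C)OC(=O)OCC[Si](C)(C)C | intermediate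
11 | 2-(trimethylsilyl)ethyl 2-[(3S,4S)-6-methoxy-4,6-dimethyl-4-({[2-(trimethylsilyl)ethoxy]carbonyl}oxy)-1,2-dioxan-3-yl]acetate, present as its potassium ester enolate (both C6 epimers) | COC1(C)C[C@](C)(OC(=O)OCC[Si](C)(C)C)[C@H](CC(=O)OCC[Si](C)(C)C)OO1 | intermediate (not isolated)
12 | 2-(trimethylsilyl)ethyl (4aS,7aS)-3-methoxy-3,4a-dimethyl-6-oxohexahydro-3H-furo[3,2-c][1,2]dioxine-7-carboxylate (epimers at the peroxyketal carbon and at the enolisable C7 of the ring system) | COC1(C)C[C@]2(C)OC(=O)C(C(=O)OCC[Si](C)(C)C)[C@@H]2OO1 | intermediate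
13 | (4aS,7aS)-3-methoxy-3,4a-dimethyl-6-oxohexahydro-3H-furo[3,2-c][1,2]dioxine-7-carboxylic acid | COC1(C)C[C@]2(C)OC(=O)C(C(=O)O)[C@@H]2OO1 | intermediate (not isolated)
14 | (4aS,7aS)-3-methoxy-3,4a-dimethyltetrahydro-3H-furo[3,2-c][1,2]dioxin-6(4H)-one (both peroxyketal epimers) | COC1(C)C[C@]2(C)OC(=O)C[C@@H]2OO1 | intermediate
15 | 3-methylbut-2-enal | CC(C)=CC=O | starting material
16 | (E)-trimethyl[(3-methylbuta-1,3-dien-1-yl)oxy]silane | C=C(C)/C=C/O[Si](C)(C)C | intermediate
17 | (2E)-4-[(3R,4aS,7aS)-3,4a-dimethyl-6-oxohexahydro-3H-furo[3,2-c][1,2]dioxin-3-yl]-3-methylbut-2-enal | O=C/C=C(\C)C[C@]1(C)C[C@]2(C)OC(=O)C[C@@H]2OO1 | intermediate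
18 | hex-5-en-1-ol | C=CCCCCO | starting material
19 | styrene | C=Cc1ccccc1 | starting material
20 | (E)-6-phenylhex-5-en-1-ol | OCCCC/C=C/c1ccccc1 | intermediate
21 | 1-phenyl-1H-tetrazole-5-thiol | Sc1nnnn1-c1ccccc1 | starting material
22 | (E)-1-phenyl-5-[(6-phenylhex-5-en-1-yl)sulfanyl]-1H-tetrazole | S(CCCC/C=C/c1ccccc1)c1nnnn1-c1ccccc1 | intermediate
23 | (E)-1-phenyl-5-[(6-phenylhex-5-en-1-yl)sulfonyl]-1H-tetrazole | O=S(=O)(CCCC/C=C/c1ccccc1)c1nnnn1-c1ccccc1 | intermediate
24 | plakortolide H, (3R,4aS,7aS)-3,4a-dimethyl-3-[(2E,4E,9E)-2-methyl-10-phenyldeca-2,4,9-trien-1-yl]tetrahydro-3H-furo[3,2-c][1,2]dioxin-6(4H)-one | C/C(=C\C=C\CCC/C=C/c1ccccc1)C[C@]1(C)C[C@]2(C)OC(=O)C[C@@H]2OO1 | target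

**Step count**

Total steps: 14 (steps 3, 9 and 11–13 prepare reagents and the side-chain fragment).
Longest linear sequence: 9 steps (1, 2, 4, 5, 6, 7, 8, 10, 14).

**Steps most likely to fail**

1. Step 7. The C2 enolate may not be captured by the carbonate: the adduct 11 may simply be protonated and stop at the monocyclic dioxane, or the carbonate may be lost by attack of alkoxide or peroxide anion, so that the C1–C2 bond never forms. The fallback uses known chemistry, sets out from 4 and returns at 14, bypassing steps 3 to 8. Stork–Zhao olefination of 4 ([Ph3PCH2I]I, NaN(SiMe3)2 in excess, THF/DMPU, −78 °C) should give (S,Z)-1-iodo-3,5-dimethylhexa-1,5-dien-3-ol F1. Acylation of its lithium alkoxide (LiN(SiMe3)2, then ClCO2Me) gives (S,Z)-1-iodo-3,5-dimethylhexa-1,5-dien-3-yl methyl carbonate F2. Iodine–magnesium exchange (iPrMgCl·LiCl, THF, −40 → 0 °C) generates the Z alkenylmagnesium species, which closes the same C1–C2 bond by intramolecular acyl substitution on the carbonate (Parham-type cyclisation) to give the butenolide (S)-5-methyl-5-(2-methylprop-2-en-1-yl)furan-2(5H)-one F3. Ozonolysis in CH2Cl2/MeOH gives (5S)-5-(2-hydroperoxy-2-methoxypropyl)-5-methylfuran-2(5H)-one F4, and Et2NH in CF3CH2OH effects the 6-exo oxa-Michael addition onto the butenolide to give 14 with the cis ring fusion. No C2 activating group is needed on this path.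

2. Step 8. The free β-carbonyl acid may ionise the methoxy peroxyketal, or the O–O bond may homolyse, at the temperature needed for decarboxylation; fluoride may also open the β-peroxy lactone by retro-Michael reaction. The fallback sets out from 13, prepared at room temperature, and returns at 14. Coupling with N-hydroxypyridine-2-thione (DCC, CH2Cl2, 0 °C, dark) gives 2-thioxopyridin-1(2H)-yl (4aS,7aS)-3-methoxy-3,4a-dimethyl-6-oxohexahydro-3H-furo[3,2-c][1,2]dioxine-7-carboxylate F5. Visible-light photolysis with t-BuSH at 10 °C (Barton reductive decarboxylation) replaces the carboxyl by hydrogen without heating; the thiol should trap the C2 radical before it attacks the peroxide.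

3. Step 10. The dienol ether may react through its α-carbon, the Lewis acid may equilibrate the E enal with its Z isomer, or the facial bias at C6 may be too small. The fallback sets out from 14 and returns at 17. The simpler enol ether 2-(trimethylsilyloxy)propene with Me3SiOTf (CH2Cl2, −78 °C) should give 1-[(3S,4aS,7aS)-3,4a-dimethyl-6-oxohexahydro-3H-furo[3,2-c][1,2]dioxin-3-yl]propan-2-one F6, which has the same spatial arrangement at C6 as 17 (the descriptor differs only by CIP priority). As a β-peroxy ketone it can be equilibrated at C6 by base through retro-oxa-Michael and oxa-Michael steps, so an unwanted epimer can be recycled. Formyl-olefination with the sodium salt of diethyl [2-(cyclohexylamino)vinyl]phosphonate (NaH, THF) gives (2E)-N-cyclohexyl-4-[(3R,4aS,7aS)-3,4a-dimethyl-6-oxohexahydro-3H-furo[3,2-c][1,2]dioxin-3-yl]-3-methylbut-2-en-1-imine F7, and aqueous oxalic acid hydrolyses it to 17, the E isomer being separated from any Z isomer.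

**Further compounds**

F1 | step 7 | (S,Z)-1-iodo-3,5-dimethylhexa-1,5-dien-3-ol | C=C(C)C[C@](/C=C\I)(C)O
F2 | step 7 | (S,Z)-1-iodo-3,5-dimethylhexa-1,5-dien-3-yl methyl carbonate | C=C(C)C[C@](/C=C\I)(C)OC(=O)OC
F3 | step 7 | (S)-5-methyl-5-(2-methylprop-2-en-1-yl)furan-2(5H)-one | C=C(C)C[C@]1(C)OC(=O)C=C1
F4 | step 7 | (5S)-5-(2-hydroperoxy-2-methoxypropyl)-5-methylfuran-2(5H)-one | COC(C)(OO)C[C@]1(C)OC(=O)C=C1
F5 | step 8 | 2-thioxopyridin-1(2H)-yl (4aS,7aS)-3-methoxy-3,4a-dimethyl-6-oxohexahydro-3H-furo[3,2-c][1,2]dioxine-7-carboxylate | COC1(C)C[C@]2(C)OC(=O)C(C(=O)ON3C=CC=CC3=S)[C@@H]2OO1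
F6 | step 10 | 1-[(3S,4aS,7aS)-3,4a-dimethyl-6-oxohexahydro-3H-furo[3,2-c][1,2]dioxin-3-yl]propan-2-one | CC(=O)C[C@]1(C)C[C@]2(C)OC(=O)C[C@@H]2OO1
F7 | step 10 | (2E)-N-cyclohexyl-4-[(3R,4aS,7aS)-3,4a-dimethyl-6-oxohexahydro-3H-furo[3,2-c][1,2]dioxin-3-yl]-3-methylbut-2-en-1-imine | C(/C=C(\C)C[C@]1(C)C[C@]2(C)OC(=O)C[C@@H]2OO1)=NC1CCCCC1
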